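The meeting opened on a neighbour of this flask, the same charge read at 1.0 min, and the chair asked what the longer run holds.

starting material 0.44 M; second substrate 0.880 M; gas 20 mM (held); time 4.0 min

    gas ⇌ reagent, rate k1*(csat - [reagent]) (k1 = 72.2 /min, csat = 20 mM)
    second substrate + reagent ⇌ second product (K2 = 637 /M, k2 = 13.7 /M/min)
    starting material + reagent ⇌ target (K3 = 60.9 /M, k3 = 69.1 /M/min)

- target at 4.0 min, in percent of the starting material charged
- the change that raises the amount of target at 4.0 min, in percent of the starting material charged most ("none" if none brings more than 2 percentage points) (eta / alpha / none)
- amount of target at 4.0 min, in percent of the starting material charged, after eta

- at the start none of reagent is dissolved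
- run time (flask): 4.0 min

I argued that we should reckon the fraction left and not the fraction made. At equilibrium, target over starting material equals the equilibrium constant of the target step times c(reagent). That constant times csat is 1.22, so one over one plus this figure gives 45.1%. I called this the floor: the fraction of starting material left at equilibrium with reagent at saturation.

I then asked whether the flask gets there. With reagent near saturation, the target step relaxes with a half-life of 0.275 min, shorter than the 4.0 min run. The target step should therefore stand near its equilibrium by the end.

Second substrate also takes up reagent, though. With its full charge set against transfer, I estimated a lower c(reagent) and 51.1% target. So I committed to a y between that and 54.9%.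

Eta leaves the floor where it stands, I said, while alpha lowers it to 29.1%. My choice was alpha. I gave no separate figure for yb.

The forecast was then read out: y 53.2%, best alpha, yb 54.1%. Its maker held that "Faster transfer can therefore add only about a point".

The simulation gives y 53.2% and best alpha, with alpha gaining 17 percentage points against 0.9 points for eta. After eta, yb is 54.1%.

The falling back of target to starting material and reagent is the main reason this flask stops short: the same run without it reaches 99.0%, not 53.2%. The same fraction left, reckoned with the 0.0188 M of reagent read at 4.00 min in place of saturation, is 46.6%, and the reading is 46.8%. In the alpha flask, the floor of 29.1% leaves room for 18 points above this flask's target, and doubling the saturation concentration gained 17 points.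

The numbers were drawn at random within sensible limits; the flask was simulated.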